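**Retrosynthetic overview**
1. The target is fisetinidol-(4α→6)-catechin. The upper unit has rings A (benzo), C (pyran) and B (catechol); the lower unit has rings D, F and E; flavan atom numbers are used. The last step removes nine benzyl groups, and the step before it closes ring F at O1–C8a of the lower unit.
2. Key disconnection O1–C8a: the C2 alkoxide adds to a C8≡C8a aryne of ring D, which is released from a C8 bromide. Oxygen enters next to the carbon that bromine leaves (cine-substitution), and ring D rises from the resorcinol to the phloroglucinol level.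
3. Enabling feature: in ring D, C8a lies between chain-bearing C4a and C8, the only unsubstituted ring carbon, and C8 is ortho to the C7 oxygen. A bromine on C8 therefore has one ortho hydrogen (on C8a) and only one aryne can form. Both the C7–O dipole and the C4–C3–C2 tether send O1 to C8a.
4. Ring D enters as symmetric 4,6-dibromoresorcinol. Its C2 (later C6) is joined to C4 of an (S)-flavanone (rings A, C, B; C2 set by rhodium catalysis), and hydroboration of the 4-arylflav-3-ene relays C3 and C4. One bromide becomes the C4a–C4 bond by opening an epoxide (lower C2 and C3 from a Sharpless kinetic resolution); the other triggers the aryne.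
5. Ring order: A/C are bought as a chromone, D is bought, and F is formed last.

Key step: step 13

Assumption: the (S)-configured biaryl bisphosphine is taken to give the (S)-flavanone, by analogy with rhodium/(S)-BINAP additions to cyclic enones; if the sense is opposite, the ligand antipode is used.

Step 1
Reactants: 1 3,4-bis(benzyloxy)benzaldehyde; 2 vinylmagnesium bromide
Product: 3 rac-1-[3,4-bis(benzyloxy)phenyl]prop-2-en-1-ol
Conditions: THF, 0 °C; aq NH4Cl
Reagents that add atoms: none
Why: Grignard 1,2-addition to a non-enolisable aldehyde gives the racemic aryl vinyl carbinol needed for the resolution.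

Step 2
Reactants: 3 rac-1-[3,4-bis(benzyloxy)phenyl]prop-2-en-1-ol
Product: 4 (R)-[3,4-bis(benzyloxy)phenyl][(S)-oxiran-2-yl]methanol
Conditions: Ti(OiPr)4 (0.15 equiv), D-(−)-diisopropyl tartrate (0.18 equiv), t-BuOOH (0.45 equiv), 4 Å MS, CH2Cl2, −20 °C
Reagents that add atoms: tert-butyl hydroperoxide CC(C)(C)OO
Why: In this Sharpless asymmetric epoxidation run as a kinetic resolution, the D-(−)-tartrate catalyst makes the (S)-alcohol react fast and epoxidises it erythro-selectively, which fixes both lower-unit stereocentres (later C2 R, C3 S), while the (R)-alcohol stays behind and is separated.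

Step 3
Reactants: 4 (R)-[3,4-bis(benzyloxy)phenyl][(S)-oxiran-2-yl]methanol
Product: 5 tert-butyl{(R)-[3,4-bis(benzyloxy)phenyl][(S)-oxiran-2-yl]methoxy}dimethylsilane
Conditions: TBSCl, imidazole, DMF, 25 °C
Reagents that add atoms: tert-butyldimethylsilyl chloride CC(C)(C)[Si](C)(C)Cl
Why: Silylation masks the future O1 with a group that can later be removed by fluoride in the presence of benzyl ethers, and no stereocentre is touched.

Step 4
Reactants: 6 7-hydroxy-4H-chromen-4-one
Product: 7 7-(benzyloxy)-4H-chromen-4-one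
Conditions: BnBr, K2CO3, DMF, 25 °C
Reagents that add atoms: benzyl bromide BrCc1ccccc1
Why: Williamson etherification of the only phenol.

Step 5
Reactants: 7 7-(benzyloxy)-4H-chromen-4-one; 8 [3,4-bis(benzyloxy)phenyl]boronic acid
Product: 9 (2S)-7-(benzyloxy)-2-[3,4-bis(benzyloxy)phenyl]chroman-4-one
Conditions: [Rh(OH)(cod)]2 (1.5 mol %), (S)-MeO-F12-BIPHEP (3.3 mol %), toluene/H2O, 25 °C
Reagents that add atoms: none
Why: The Hayashi–Miyaura asymmetric 1,4-addition of an arylboronic acid to a chromone sets upper C2 under ligand control, and the nearly neutral two-phase medium avoids retro-oxa-Michael opening of the flavanone.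

Step 6
Reactants: 10 4,6-dibromobenzene-1,3-diol
Product: 11 4,6-dibromo-2-iodobenzene-1,3-diol
Conditions: N-iodosuccinimide, MeCN, 0 → 25 °C
Reagents that add atoms: N-iodosuccinimide O=C1CCC(=O)N1I
Why: Electrophilic aromatic iodination can only occur at C2, the one free position ortho to both hydroxyl groups.

Step 7
Reactants: 11 4,6-dibromo-2-iodobenzene-1,3-diol
Product: 12 1,3-bis(benzyloxy)-4,6-dibromo-2-iodobenzene
Conditions: BnBr, K2CO3, DMF, 60 °C
Reagents that add atoms: benzyl bromide BrCc1ccccc1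
Why: Twofold Williamson etherification gives the symmetric ring D building block.

Step 8
Reactants: 12 1,3-bis(benzyloxy)-4,6-dibromo-2-iodobenzene; 9 (2S)-7-(benzyloxy)-2-[3,4-bis(benzyloxy)phenyl]chroman-4-one
Product: 15 (2S)-7-(benzyloxy)-2-[3,4-bis(benzyloxy)phenyl]-4-[2,6-bis(benzyloxy)-3,5-dibromophenyl]-2H-chromene, via arylmagnesium chloride 13 (not isolated), via tertiary flavan-4-ol 14 (not isolated)
Conditions: 12, i-PrMgCl·LiCl, THF, −30 °C; LaCl3·2LiCl, then 9, −30 → 0 °C; aq NH4Cl; then p-TsOH·H2O (5 mol %), toluene, 25 °C, dark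
Reagents that add atoms: none
Why: Iodine–magnesium exchange is selective for iodide over bromide, the lanthanum-promoted Grignard 1,2-addition suppresses enolisation, and the doubly benzylic tertiary alcohol loses water by E1 dehydration; this makes the C4–C6 bond at a site fixed by the iodide and leaves C2 untouched.

Step 9
Reactants: 15 (2S)-7-(benzyloxy)-2-[3,4-bis(benzyloxy)phenyl]-4-[2,6-bis(benzyloxy)-3,5-dibromophenyl]-2H-chromene
Product: 17 (2R,3S,4S)-7-(benzyloxy)-2-[3,4-bis(benzyloxy)phenyl]-4-[2,6-bis(benzyloxy)-3,5-dibromophenyl]chroman-3-ol, via alkylborane 16 (not isolated)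
Conditions: BH3·SMe2, THF, 0 → 25 °C; then NaOH, H2O2, 0 °C
Reagents that add atoms: hydrogen peroxide OO
Why: In the Brown hydroboration–oxidation boron goes to the less substituted C3 and the H/B pair adds syn to the face opposite ring B, so C2 alone sets C3 (OH trans to ring B) and C4 (ring D trans to OH) in one event, and the oxidation proceeds with retention.

Step 10
Reactants: 17 (2R,3S,4S)-7-(benzyloxy)-2-[3,4-bis(benzyloxy)phenyl]-4-[2,6-bis(benzyloxy)-3,5-dibromophenyl]chroman-3-ol; 5 tert-butyl{(R)-[3,4-bis(benzyloxy)phenyl][(S)-oxiran-2-yl]methoxy}dimethylsilane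
Product: 19 seco-dimer diol (upper 3-OH and lower 3-OH free; lower C2 as OTBS; Br on C8 of ring D), via dilithio species 18 (not isolated)
Conditions: 17, n-BuLi (2.1 equiv), THF, −78 °C; then 5, BF3·OEt2, −78 °C; aq NaHCO3
Reagents that add atoms: none
Why: After deprotonation of the 3-OH, bromine–lithium exchange of one of the two bromides (equivalent through rotation about C4–C6) gives an aryllithium with no leaving group ortho to it; this opens the BF3-activated terminal epoxide at CH2, so lower C2 and C3 come unchanged from 5.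

Step 11
Reactants: 19 seco-dimer diol
Product: 20 seco-dimer silyl ether (both 3-OH groups benzylated)
Conditions: 2-benzyloxy-1-methylpyridinium triflate (4 equiv), MgO, PhCF3, 85 °C
Reagents that add atoms: 2-benzyloxy-1-methylpyridinium triflate C[n+]1ccccc1OCc1ccccc1.[O-]S(=O)(=O)C(F)(F)F
Why: Neutral thermal benzyl transfer protects both secondary alcohols without forming an alkoxide, which avoids migration of the neighbouring silyl group from the C2 oxygen to the C3 oxygen.

Step 12
Reactants: 20 seco-dimer silyl ether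
Product: 21 seco-dimer alcohol (free lower C2–OH; Br on C8)
Conditions: Bu4NF, THF, 0 → 25 °C
Reagents that add atoms: none
Why: Fluoride desilylation frees only the future O1, and the benzyl ethers, the aryl bromide and all stereocentres are inert.

Step 13
Reactants: 21 seco-dimer alcohol
Product: 24 nona-O-benzyl fisetinidol-(4α→6)-catechin, via aryne alkoxide 22 (not isolated), via C8 aryllithium 23 (not isolated)
Conditions: LiN(iPr)2 (4 equiv), THF, −78 → 0 °C; aq NH4Cl
Reagents that add atoms: none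
Why: The amide first makes the C2 lithium alkoxide and then removes the only hydrogen ortho to bromine on ring D (C8a–H); loss of LiBr gives the C8≡C8a aryne 22, the tethered alkoxide adds to C8a, and the C8 aryllithium 23 is protonated by diisopropylamine, so bromine leaves C8 while oxygen enters at C8a (cine-substitution by elimination–addition). The closest known reaction type is the base-induced aryne cyclisation of ω-(halophenyl)alkanols to chromans and dihydrobenzofurans. Ring F closes in the 6-exo-dig mode, with C8a inside and C8 outside the new ring. No stereocentre is formed, and C2 keeps its configuration because its C–O bond is never broken, which is the advantage of making the aryl–oxygen bond instead of the ionisable benzylic one next to electron-rich ring E. Selectivity is needed twice: only one aryne can form because the other position ortho to bromine carries the C7 benzyloxy group, and attack at C8a over C8 is favoured both by the inductive polarisation of a 3-alkoxyaryne and by ring size (six against seven), while the C3 oxygen, which would close a five-membered ring, is blocked as its benzyl ether. In one operation the step closes ring F, installs the third oxygen of ring D and erases the auxiliary bromine.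

Step 14
Reactants: 24 nona-O-benzyl fisetinidol-(4α→6)-catechin
Product: 25 fisetinidol-(4α→6)-catechin (target)
Conditions: H2 (1 atm), Pd(OH)2/C, THF/MeOH, 25 °C
Reagents that add atoms: none
Why: Neutral catalytic hydrogenolysis removes all nine benzyl ethers, while the ring C–O bonds and the C4–C6 interflavan bond are expected to survive, as is usual for benzylated proanthocyanidins.

**Compound list**
1 | 3,4-bis(benzyloxy)benzaldehyde | O=Cc1ccc(OCc2ccccc2)c(OCc2ccccc2)c1 | starting material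
2 | vinylmagnesium bromide | C=C[Mg]Br | starting material
3 | rac-1-[3,4-bis(benzyloxy)phenyl]prop-2-en-1-ol | C=CC(O)c1ccc(OCc2ccccc2)c(OCc2ccccc2)c1 | intermediate
4 | (R)-[3,4-bis(benzyloxy)phenyl][(S)-oxiran-2-yl]methanol | C1O[C@@H]1[C@@H](c1ccc(OCc2ccccc2)c(OCc2ccccc2)c1)O | intermediate
5 | tert-butyl{(R)-[3,4-bis(benzyloxy)phenyl][(S)-oxiran-2-yl]methoxy}dimethylsilane | C1O[C@@H]1[C@@H](c1ccc(OCc2ccccc2)c(OCc2ccccc2)c1)O[Si](C)(C)C(C)(C)C | intermediate
6 | 7-hydroxy-4H-chromen-4-one | O=c1ccoc2cc(O)ccc12 | starting material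
7 | 7-(benzyloxy)-4H-chromen-4-one | O=c1ccoc2cc(OCc3ccccc3)ccc12 | intermediate
8 | [3,4-bis(benzyloxy)phenyl]boronic acid | OB(O)c1ccc(OCc2ccccc2)c(OCc2ccccc2)c1 | starting material
9 | (2S)-7-(benzyloxy)-2-[3,4-bis(benzyloxy)phenyl]chroman-4-one | c1ccccc1COc1ccc2c(c1)O[C@H](c1ccc(OCc3ccccc3)c(OCc3ccccc3)c1)CC2=O | intermediate
10 | 4,6-dibromobenzene-1,3-diol | Oc1cc(O)c(Br)cc1Br | starting material
11 | 4,6-dibromo-2-iodobenzene-1,3-diol | Oc1c(I)c(O)c(Br)cc1Br | intermediate
12 | 1,3-bis(benzyloxy)-4,6-dibromo-2-iodobenzene | Ic1c(OCc2ccccc2)c(Br)cc(Br)c1OCc1ccccc1 | intermediate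
13 | [2,6-bis(benzyloxy)-3,5-dibromophenyl]magnesium chloride (not isolated) | Cl[Mg]c1c(OCc2ccccc2)c(Br)cc(Br)c1OCc1ccccc1 | intermediate
14 | (2S)-4-aryl tertiary flavan-4-ol, C4 epimers (not isolated) | c1ccccc1COc1ccc2c(c1)O[C@H](c1ccc(OCc3ccccc3)c(OCc3ccccc3)c1)CC2(O)c1c(OCc3ccccc3)c(Br)cc(Br)c1OCc1ccccc1 | intermediate
15 | (2S)-7-(benzyloxy)-2-[3,4-bis(benzyloxy)phenyl]-4-[2,6-bis(benzyloxy)-3,5-dibromophenyl]-2H-chromene | c1ccccc1COc1ccc2c(c1)O[C@H](c1ccc(OCc3ccccc3)c(OCc3ccccc3)c1)C=C2c1c(OCc3ccccc3)c(Br)cc(Br)c1OCc1ccccc1 | intermediate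
16 | C3 alkylborane, boron trans to ring B and to ring D (not isolated) | c1ccccc1COc1ccc2c(c1)O[C@H](c1ccc(OCc3ccccc3)c(OCc3ccccc3)c1)[C@@H](B)[C@@H]2c1c(OCc3ccccc3)c(Br)cc(Br)c1OCc1ccccc1 | intermediate
17 | (2R,3S,4S)-7-(benzyloxy)-2-[3,4-bis(benzyloxy)phenyl]-4-[2,6-bis(benzyloxy)-3,5-dibromophenyl]chroman-3-ol | c1ccccc1COc1ccc2c(c1)O[C@H](c1ccc(OCc3ccccc3)c(OCc3ccccc3)c1)[C@@H](O)[C@@H]2c1c(OCc3ccccc3)c(Br)cc(Br)c1OCc1ccccc1 | intermediate
18 | lithium 3-alkoxide and ring D aryllithium (not isolated) | c1ccccc1COc1ccc2c(c1)O[C@H](c1ccc(OCc3ccccc3)c(OCc3ccccc3)c1)[C@@H](O[Li])[C@@H]2c1c(OCc3ccccc3)c(Br)cc([Li])c1OCc1ccccc1 | intermediate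
19 | seco-dimer diol (upper 2R,3S,4S; lower C2 R as OTBS, C3 S as OH; Br on C8) | c1ccccc1COc1ccc2c(c1)O[C@H](c1ccc(OCc3ccccc3)c(OCc3ccccc3)c1)[C@@H](O)[C@@H]2c1c(OCc3ccccc3)c(Br)cc(c1OCc1ccccc1)C[C@H](O)[C@@H](c1ccc(OCc3ccccc3)c(OCc3ccccc3)c1)O[Si](C)(C)C(C)(C)C | intermediate
20 | seco-dimer silyl ether (both 3-O-benzyl) | c1ccccc1COc1ccc2c(c1)O[C@H](c1ccc(OCc3ccccc3)c(OCc3ccccc3)c1)[C@@H](OCc1ccccc1)[C@@H]2c1c(OCc3ccccc3)c(Br)cc(c1OCc1ccccc1)C[C@H](OCc1ccccc1)[C@@H](c1ccc(OCc3ccccc3)c(OCc3ccccc3)c1)O[Si](C)(C)C(C)(C)C | intermediate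
21 | seco-dimer alcohol (free lower C2–OH; Br on C8) | c1ccccc1COc1ccc2c(c1)O[C@H](c1ccc(OCc3ccccc3)c(OCc3ccccc3)c1)[C@@H](OCc1ccccc1)[C@@H]2c1c(OCc3ccccc3)c(Br)cc(c1OCc1ccccc1)C[C@H](OCc1ccccc1)[C@@H](c1ccc(OCc3ccccc3)c(OCc3ccccc3)c1)O | intermediate
22 | C8≡C8a aryne of ring D with lithium C2 alkoxide (not isolated) | c1ccccc1COc1ccc2c(c1)O[C@H](c1ccc(OCc3ccccc3)c(OCc3ccccc3)c1)[C@@H](OCc1ccccc1)[C@@H]2C1=C(OCc3ccccc3)C#CC(=C1OCc1ccccc1)C[C@H](OCc1ccccc1)[C@@H](c1ccc(OCc3ccccc3)c(OCc3ccccc3)c1)O[Li] | intermediate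
23 | ring-closed C8 aryllithium (not isolated) | c1ccccc1COc1ccc2c(c1)O[C@H](c1ccc(OCc3ccccc3)c(OCc3ccccc3)c1)[C@@H](OCc1ccccc1)[C@@H]2c1c(OCc3ccccc3)c([Li])c2c(c1OCc1ccccc1)C[C@H](OCc1ccccc1)[C@@H](c1ccc(OCc3ccccc3)c(OCc3ccccc3)c1)O2 | intermediate
24 | nona-O-benzyl fisetinidol-(4α→6)-catechin | c1ccccc1COc1ccc2c(c1)O[C@H](c1ccc(OCc3ccccc3)c(OCc3ccccc3)c1)[C@@H](OCc1ccccc1)[C@@H]2c1c(OCc3ccccc3)cc2c(c1OCc1ccccc1)C[C@H](OCc1ccccc1)[C@@H](c1ccc(OCc3ccccc3)c(OCc3ccccc3)c1)O2 | intermediate
25 | fisetinidol-(4α→6)-catechin (upper 2R,3S,4S; lower 2R,3S) | Oc1ccc2c(c1)O[C@H](c1ccc(O)c(O)c1)[C@@H](O)[C@@H]2c1c(O)cc2c(c1O)C[C@H](O)[C@@H](c1ccc(O)c(O)c1)O2 | target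

**Step count**
- Total step count: 14.
- Longest linear sequence: 9 steps (10 → 11 → 12 → 15 → 17 → 19 → 20 → 21 → 24 → 25). The branch from 6 is equally long.

**Steps most likely to fail**

Step 13 is the first risk. Removal of C8a–H next to bromine may be slow. In that case amide addition to the aryne, or base-induced loss of the upper C3 benzyloxy group after deprotonation at C4, could take over.
- The fallback replaces elimination–addition by ipso substitution of fluoride. This is an intramolecular SNAr of an alkoxide on a 3,5-dialkoxyfluorobenzene, a known type of pyran closure for flavan-3-ols.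
- It sets out from 9. Commercial 5-fluorobenzene-1,3-diol is iodinated between its hydroxyl groups to 5-fluoro-2-iodobenzene-1,3-diol F1 and benzylated to 1,3-bis(benzyloxy)-5-fluoro-2-iodobenzene F2.
- The operations of step 8 with 9 give the 4-(fluoroaryl)-2H-chromene F3, and those of step 9 give the 4-(fluoroaryl)flavan-3-ol F4.
- n-BuLi (two equivalents) lithiates F4 between fluorine and benzyloxy, at either of two equivalent positions. Opening of 5 with BF3·OEt2 then gives the fluoro diol F5.
- Benzylation as in step 11 gives the fluoro silyl ether F6, and Bu4NF gives the fluoro alcohol F7. KH in DMF closes ring F at C8a with loss of fluoride, and the route is rejoined at 24.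

Step 8 is the second risk. The basic, doubly ortho-substituted aryl nucleophile may enolise the flavanone, which would open ring C by retro-oxa-Michael reaction and erode the configuration at C2. It may also fail to transfer at all.
- The fallback makes the C4–C6 bond by cross-coupling and sets out from 9.
- KN(SiMe3)2 and N-phenylbis(trifluoromethanesulfonimide) at −78 °C give the flavanone enol triflate F8.
- 13 is transmetalated with ZnCl2 to the arylzinc chloride F9.
- Negishi coupling with Pd(PPh3)4, in which the vinyl triflate reacts ahead of the hindered aryl bromides, comes back at 15.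

Step 9 is the third risk. Hydroboration of the crowded trisubstituted alkene may be sluggish or show poor facial selectivity.
- The fallback reverses the order, oxygen first and aryl second. It sets out from 9 and also bypasses step 8.
- NaBH4 gives the flavan-4-ol F10, and methanesulfonyl chloride with Et3N gives the 2-aryl-2H-chromene F11.
- Dimethyldioxirane epoxidises the face opposite ring B to the flav-3-ene oxide F12.
- CuI-catalysed opening at benzylic C4 by 13, anti to the oxygen, gives the all-trans product and comes back at 17.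

Further compounds
F1 | step 13 | 5-fluoro-2-iodobenzene-1,3-diol | Oc1cc(F)cc(O)c1I
F2 | step 13 | 1,3-bis(benzyloxy)-5-fluoro-2-iodobenzene | Ic1c(OCc2ccccc2)cc(F)cc1OCc1ccccc1
F3 | step 13 | 4-(fluoroaryl)-2H-chromene, (2S) | c1ccccc1COc1ccc2c(c1)O[C@H](c1ccc(OCc3ccccc3)c(OCc3ccccc3)c1)C=C2c1c(OCc3ccccc3)cc(F)cc1OCc1ccccc1
F4 | step 13 | 4-(fluoroaryl)flavan-3-ol, (2R,3S,4S) | c1ccccc1COc1ccc2c(c1)O[C@H](c1ccc(OCc3ccccc3)c(OCc3ccccc3)c1)[C@@H](O)[C@@H]2c1c(OCc3ccccc3)cc(F)cc1OCc1ccccc1
F5 | step 13 | fluoro diol (F on C8a; lower C2 as OTBS) | c1ccccc1COc1ccc2c(c1)O[C@H](c1ccc(OCc3ccccc3)c(OCc3ccccc3)c1)[C@@H](O)[C@@H]2c1c(OCc3ccccc3)cc(F)c(c1OCc1ccccc1)C[C@H](O)[C@@H](c1ccc(OCc3ccccc3)c(OCc3ccccc3)c1)O[Si](C)(C)C(C)(C)C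
F6 | step 13 | fluoro silyl ether (both 3-O-benzyl) | c1ccccc1COc1ccc2c(c1)O[C@H](c1ccc(OCc3ccccc3)c(OCc3ccccc3)c1)[C@@H](OCc1ccccc1)[C@@H]2c1c(OCc3ccccc3)cc(F)c(c1OCc1ccccc1)C[C@H](OCc1ccccc1)[C@@H](c1ccc(OCc3ccccc3)c(OCc3ccccc3)c1)O[Si](C)(C)C(C)(C)C
F7 | step 13 | fluoro alcohol (free lower C2–OH) | c1ccccc1COc1ccc2c(c1)O[C@H](c1ccc(OCc3ccccc3)c(OCc3ccccc3)c1)[C@@H](OCc1ccccc1)[C@@H]2c1c(OCc3ccccc3)cc(F)c(c1OCc1ccccc1)C[C@H](OCc1ccccc1)[C@@H](c1ccc(OCc3ccccc3)c(OCc3ccccc3)c1)O
F8 | step 8 | flavanone enol triflate, (2S) | c1ccccc1COc1ccc2c(c1)O[C@H](c1ccc(OCc3ccccc3)c(OCc3ccccc3)c1)C=C2OS(=O)(=O)C(F)(F)F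
F9 | step 8 | [2,6-bis(benzyloxy)-3,5-dibromophenyl]zinc chloride | Cl[Zn]c1c(OCc2ccccc2)c(Br)cc(Br)c1OCc1ccccc1
F10 | step 9 | flavan-4-ol, (2S), C4 epimers | c1ccccc1COc1ccc2c(c1)O[C@H](c1ccc(OCc3ccccc3)c(OCc3ccccc3)c1)CC2O
F11 | step 9 | 2-aryl-2H-chromene, (2S) | c1ccccc1COc1ccc2c(c1)O[C@H](c1ccc(OCc3ccccc3)c(OCc3ccccc3)c1)C=C2
F12 | step 9 | flav-3-ene oxide, oxygen trans to ring B | c1ccccc1COc1ccc2c(c1)O[C@H](c1ccc(OCc3ccccc3)c(OCc3ccccc3)c1)[C@H]3O[C@@H]23
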